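The whole route rests on cutting the bond between arene carbon C2 (ortho to the tigloyloxy-bearing C1, para to the ring methyl) and the fully substituted oxirane carbon C2. Because that oxirane carbon carries two one-carbon arms (ring CH2 and CH2O), it is traced back to the sp2 carbon of a 2-aryl allyl alcohol. The key step, a Suzuki–Miyaura coupling of the aryl bromide that already bears the tiglate with 2-(pinacolboryl)prop-2-en-1-ol, joins both halves at this carbon in one operation and delivers a prochiral allylic alcohol. A tartrate-controlled Sharpless epoxidation then sets the single stereocentre, and the epoxy alcohol is acylated in the same flask.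

Key step: step 3

Remark: boronate 5 is taken as a catalogue building block; otherwise it is one step from prop-2-yn-1-ol by copper-catalysed Markovnikov protoboration with bis(pinacolato)diboron.

Step 1
Reactants: 1 4-methoxy-3-methylphenol
Product: 2 2-bromo-4-methoxy-5-methylphenol
Conditions: NBS (1.0 equiv), CH2Cl2, −20 → 0 °C, dark
Reagents that add atoms: N-bromosuccinimide (NBS), O=C1CCC(=O)N1Br
Why: Electrophilic aromatic bromination, in which the free hydroxyl is the strongest director, its para position is blocked by OMe, and of its two ortho carbons the one para to the ring methyl and flanked by H should react in preference to the one wedged between OH and CH3.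

Step 2
Reactants: 2 2-bromo-4-methoxy-5-methylphenol; 3 tigloyl chloride [(E)-2-methylbut-2-enoyl chloride]
Product: 4 2-bromo-4-methoxy-5-methylphenyl (E)-2-methylbut-2-enoate
Conditions: pyridine, DMAP (cat.), CH2Cl2, 0 °C → rt
Reagents that add atoms: none
Why: DMAP-catalysed O-acylation of the phenol with the acid chloride, using the weak base pyridine so that vinylketene formation and deconjugation are avoided and the (E)-tiglate geometry is kept.

Step 3
Reactants: 4 2-bromo-4-methoxy-5-methylphenyl (E)-2-methylbut-2-enoate; 5 2-(4,4,5,5-tetramethyl-1,3,2-dioxaborolan-2-yl)prop-2-en-1-ol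
Product: 6 2-(3-hydroxyprop-1-en-2-yl)-4-methoxy-5-methylphenyl (E)-2-methylbut-2-enoate
Conditions: XPhos Pd G3 (2 mol%), 0.5 M aq. K3PO4 (2 equiv), THF, degassed, rt → 40 °C
Reagents that add atoms: none
Why: Suzuki–Miyaura cross-coupling: Pd(0) inserts into the C–Br bond at arene C2, the base-activated alkenyl boronate transmetalates, and reductive elimination forms the bond between arene C2 and the alkene carbon that becomes oxirane C2 in step 4. The closest known reaction type is the coupling of ortho-substituted aryl bromides with 1,1-disubstituted alkenyl pinacolboronates (isopropenyl type) under dialkylbiarylphosphine catalysis. No ring is closed and no stereocentre is formed; the step deliberately delivers a prochiral 1,1-disubstituted allylic alcohol whose free OH directs the face-selective epoxidation that follows. The selectivity needed is chemoselectivity, namely C–Br activation without hydrolysis or O-to-O migration of the aryl tiglate and without engaging its electron-poor alkene; a fast precatalyst near room temperature with a biphasic phosphate base should secure this, and the site of coupling is fixed by the bromine placed in step 1.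

Step 4
Reactants: 6 2-(3-hydroxyprop-1-en-2-yl)-4-methoxy-5-methylphenyl (E)-2-methylbut-2-enoate; 7 2-methylpropanoic anhydride (isobutyric anhydride)
Product: 9 [(2R)-2-{5-methoxy-4-methyl-2-[(E)-2-methylbut-2-enoyloxy]phenyl}oxiran-2-yl]methyl 2-methylpropanoate (target CNP0256150.1), via (S)-epoxy alcohol 8 (not isolated)
Conditions: Ti(OiPr)4 (10 mol%), L-(+)-DIPT (12 mol%), TBHP (anhydrous, 1.5 equiv), 4 Å MS, CH2Cl2, −20 °C; then P(OMe)3 (0.5 equiv), −20 °C; then 7 (2.5 equiv), Et3N, DMAP (cat.), −20 → 0 °C; NaHCO3 work-up
Reagents that add atoms: tert-butyl hydroperoxide (TBHP), CC(C)(C)OO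
Why: Katsuki–Sharpless asymmetric epoxidation of the 2-substituted allylic alcohol, in which the titanium–L-(+)-tartrate complex bound to the allylic OH should deliver the peroxide oxygen to the alkene face that gives the (S)-epoxy alcohol (the sense established for 2-substituted allyl alcohols such as methallyl alcohol), followed by in-situ acylation of the primary OH (Sharpless in-situ derivatisation), which does not touch the stereocentre and changes its descriptor to R only through the CIP priorities.

Compound list
1 | 4-methoxy-3-methylphenol | Cc1cc(O)ccc1OC | starting material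
2 | 2-bromo-4-methoxy-5-methylphenol | Cc1cc(O)c(Br)cc1OC | intermediate
3 | tigloyl chloride [(E)-2-methylbut-2-enoyl chloride] | C/C=C(\C)C(=O)Cl | starting material
4 | 2-bromo-4-methoxy-5-methylphenyl (E)-2-methylbut-2-enoate | C/C=C(\C)C(=O)Oc1cc(C)c(OC)cc1Br | intermediate
5 | 2-(4,4,5,5-tetramethyl-1,3,2-dioxaborolan-2-yl)prop-2-en-1-ol | C=C(CO)B1OC(C)(C)C(C)(C)O1 | starting material
6 | 2-(3-hydroxyprop-1-en-2-yl)-4-methoxy-5-methylphenyl (E)-2-methylbut-2-enoate | C/C=C(\C)C(=O)Oc1cc(C)c(OC)cc1C(=C)CO | intermediate
7 | 2-methylpropanoic anhydride (isobutyric anhydride) | CC(C)C(=O)OC(=O)C(C)C | starting material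
8 | 2-[(2S)-2-(hydroxymethyl)oxiran-2-yl]-4-methoxy-5-methylphenyl (E)-2-methylbut-2-enoate (not isolated) | C/C=C(\C)C(=O)Oc1cc(C)c(OC)cc1[C@]1(CO)CO1 | intermediate
9 | [(2R)-2-{5-methoxy-4-methyl-2-[(E)-2-methylbut-2-enoyloxy]phenyl}oxiran-2-yl]methyl 2-methylpropanoate | C/C=C(\C)C(=O)Oc1cc(C)c(OC)cc1[C@]1(COC(=O)C(C)C)CO1 | target

Total step count: 4
Longest linear sequence: 4 steps (1 → 2 → 4 → 6 → 9)

Steps most likely to fail

Step 4. The 2-aryl epoxy alcohol is acid-sensitive and may be opened by titanium alkoxides before it is trapped. Facial control may also erode if the ortho acyloxy group competes for titanium. The fallback replaces the hydroxyl-directed epoxidation by a non-directed one after acylation. It sets out from 6, which is acylated with 7 (Et3N, DMAP, CH2Cl2, 0 °C) to give 2-[3-(2-methylpropanoyloxy)prop-1-en-2-yl]-4-methoxy-5-methylphenyl (E)-2-methylbut-2-enoate F1. A Shi-type asymmetric epoxidation follows (Oxone, carbohydrate-derived lactam ketone catalyst of the series suited to 1,1-disubstituted alkenes, buffered MeCN/DMM–water, 0 °C). The catalyst enantiomer that delivers the (R)-epoxide is chosen, and the fallback comes back to the route at 9. The electrophilic dioxirane should attack the electron-rich styrenic alkene and leave the electron-poor tiglate alkene alone.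

Step 3. The aryl tiglate may be hydrolysed, or may migrate to the newly introduced primary hydroxyl, under the basic coupling conditions; protodeboronation of 5 is a further risk. The fallback couples first and esterifies afterwards. It sets out from 2, which carries no ester and is coupled with 5 under standard aqueous conditions (Pd(dppf)Cl2, K2CO3, dioxane/H2O, 80 °C) to give 2-(2-hydroxy-5-methoxy-4-methylphenyl)prop-2-en-1-ol F2. Only the phenoxide is then acylated (K2CO3, acetone, 0 °C, 1.0 equiv of 3), relying on the much higher acidity of the phenol over the primary alcohol. The fallback comes back to the route at 6.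

Step 1. Regiocontrol may be poor (attack ortho to OMe or between OH and CH3), and over-bromination or oxidation of the p-methoxyphenol to a quinone is possible. The fallback uses directed ortho-metalation and sets out from 1. Carbamoylation (N,N-diethylcarbamoyl chloride, K2CO3, MeCN, reflux) gives 4-methoxy-3-methylphenyl N,N-diethylcarbamate F3. Treatment with s-BuLi/TMEDA (THF, −78 °C) should deprotonate the unhindered carbon ortho to the carbamate to give 2-lithio-4-methoxy-5-methylphenyl N,N-diethylcarbamate F4. This is quenched at −78 °C with 1,2-dibromotetrachloroethane, before anionic Fries rearrangement can set in, to give 2-bromo-4-methoxy-5-methylphenyl N,N-diethylcarbamate F5. Cleavage of the carbamate (KOH, EtOH/H2O, reflux) comes back to the route at 2.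

Further compounds
F1 | step 4 | 2-[3-(2-methylpropanoyloxy)prop-1-en-2-yl]-4-methoxy-5-methylphenyl (E)-2-methylbut-2-enoate | C/C=C(\C)C(=O)Oc1cc(C)c(OC)cc1C(=C)COC(=O)C(C)C
F2 | step 3 | 2-(2-hydroxy-5-methoxy-4-methylphenyl)prop-2-en-1-ol | C=C(CO)c1cc(OC)c(C)cc1O
F3 | step 1 | 4-methoxy-3-methylphenyl N,N-diethylcarbamate | CCN(CC)C(=O)Oc1ccc(OC)c(C)c1
F4 | step 1 | 2-lithio-4-methoxy-5-methylphenyl N,N-diethylcarbamate (not isolated) | [Li]c1cc(OC)c(C)cc1OC(=O)N(CC)CC
F5 | step 1 | 2-bromo-4-methoxy-5-methylphenyl N,N-diethylcarbamate | CCN(CC)C(=O)Oc1cc(C)c(OC)cc1Br
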